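A clock reading taken at one enzyme loading cannot be carried to another, so the meeting began by wiping time off the blackboard.

| setting | delta | epsilon | eta | Saturday's | Monday's |
|---|---|---|---|---|---|
| starting material | 0.050 M | 0.050 M | 0.050 M | 0.050 M | 0.050 M |
| protic impurity | 0.0064 M | 0.011 M | 0.010 M | 0.00500 M | 0.0100 M |
| free enzyme | 0.0016 mol% | 0.0016 mol% | 0.0018 mol% | 0.0025 mol% | 0.0016 mol% |
| temperature | 22 °C | 37 °C | 22 °C | 37 °C | 37 °C |
| remark | run made earlier | run made earlier | run made earlier |  |  |
| time |  |  |  | 2.5 d | 2.5 d |

delta run (percent of the starting material charged)

| time / d | target / % | starting material / % |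
|---|---|---|
| 0.208 | 8 | 85 |
| 0.417 | 17 | 73 |
| 0.625 | 27 | 64 |
| 1.25 | 42 | 45 |
| 2.50 | 56 | 21 |

epsilon run (percent of the starting material charged)

| time / h | target / % | starting material / % |
|---|---|---|
| 2.50 | 12 | 72 |
| 5.00 | 16 | 61 |
| 8.00 | 26 | 54 |
| 15.0 | 36 | 36 |
| 30.0 | 34 | 17 |

eta run (percent of the starting material charged)

| time / d | target / % | starting material / % |
|---|---|---|
| 0.500 | 23 | 61 |
| 1.04 | 37 | 42 |
| 1.67 | 48 | 30 |
| 2.00 | 53 | 21 |
| 2.50 | 53 | 14 |

(standard deviation of a reading: 2 percentage points)

- which one finishes higher in amount of target, in percent of the starting material charged ("neither" within 2 percentage points) (Saturday's / Monday's / neither)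
- amount of target at the end, in percent of the starting material charged, Saturday's
- amount of target at the end, in percent of the starting material charged, Monday's

- the earlier runs were read with a standard deviation of 2 percentage points
- on the list of suspects stand: starting material + free enzyme -> target + free enzyme; target -> over-reaction product; starting material + protic impurity -> quenched substrate; free enzyme -> unfolded enzyme

Minutes. As minute-taker I argued my own reckoning. If both steps are taken as first order, the rate at which target is used divided by the rate at which it is made is κ[target]/[starting material], with time gone. At the top of a target curve that quotient is one. The epsilon run's target stands nearly still over its last two readings, so I took that pair for the top, and their averages give κ = 0.757, the overrun ratio, over-reaction constant over enzyme constant (a selectivity factor), for 0.0016 mol% at 37 °C, a reading that carries the scatter of those readings. With x the fraction left of the starting material that escapes quench, [target] = s(x^κ − x)/(1 − κ), where s is that surviving share.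

The chair asked for s. I took one starting material lost per impurity, giving 90.0% for Saturday's and 80.0% for Monday's. The same late epsilon readings give a decay of 1.20 /d, so Monday's x is 0.0497. Saturday's loading, assumed proportional, divides κ to 0.485 and brings x to 0.00919. That made 16.4% for Saturday's and 17.6% for Monday's, a gap of 1.2 percentage points, inside the margin.

The forecast answered neither, with 25% for Saturday's and 24.5% for Monday's: “These are effectively equal.” Its figures stand higher than mine, though the choice is the same.

The flasks give 19.1% for Saturday's and 18.9% for Monday's, so neither, as forecast, with both forecast figures higher than the result.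

    starting material + free enzyme → target + free enzyme, rate k1*[starting material]^1.5*[free enzyme]/(1 + ([starting material]/Kh1)^1.5) (37.0 mM, k = 6.60 × 10⁵ /M^1.5/h, Ea = 41.0 kJ/mol)
    target → over-reaction product (k = 0.0330 /h, Ea = 112 kJ/mol)
    starting material + protic impurity → quenched substrate (k = 8.30 /M/h, Ea = 53.0 kJ/mol)
    free enzyme → unfolded enzyme (k = 0.00160 /h, Ea = 205 kJ/mol)
    (constants at 37 °C)

In Monday's flask, target is made 2.34 times as fast as it is used at 0.466 d, but that quotient has dropped to 0.267 at 2.50 d, so the flask is read well past its top. The overrun ratio, applied to Monday's final amounts as a first-order estimate, gives 0.442 for that quotient, higher than the flask's own value.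

For Monday's flask stopped at 15 h, x is 0.472 and κ gives 31.1% of target. The computed flask holds 34.1%.

The data were generated by integration with made-up constants; scatter was added.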